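**Plan**

- Retrosynthesis: the five benzyl ethers come off last. The hemiketal is then cut at C2'–OH and C2'–O7, which reopens the dihydrofuran ring (O7–C7–C8–C2–C2') to a 4-hydroxybenzyl CH2 on the spiro carbon C2. Next C2–CH2Ar (enolate benzylation) and C2–C8 (ketone α-arylation) are cut.
- Enabling feature: C2' is benzylic and para to the free OH of the 4-hydroxyphenyl ring, carries two oxygens (O7 and OH) and sits on the fully substituted C2. It is therefore the carbonyl oxidation level of a CH2 that two successive quinone methide cycles can reach.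
- Forward: kaempferol is turned into its 8-bromo-7-O-MOM-3,5,4'-tri-O-benzyl ether. Pd coupling joins it to 4,6-bis(benzyloxy)benzofuranone (C8–C2), and benzylation with 4-(MOM-oxy)benzyl bromide adds C2–CH2. Acid frees the two phenols, DDQ/water closes the only new ring (the dihydrofuran), and hydrogenolysis finishes.
- Stereochemistry: C2 comes from a cinchona phase-transfer benzylation of the planar enolate. C2' settles under thermodynamic control through ring–chain equilibration of the hemiketal next to C2.

Key step: step 12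

Remark 1 (numbering): C2, C3 and O1 belong to the benzofuran-3(2H)-one, C2' is the hemiketal carbon, and O7, C7, C8 are kaempferol positions.
Remark 2: the (R) configuration at C2' (OH cis to the C3 carbonyl, aryl cis to O1) is assumed to be the equilibrium epimer, since this centre epimerises through the ring-opened 2-aroyl ketone.
Remark 3: which pseudoenantiomeric cinchona salt gives (S) at C2 cannot be derived from precedent for this enolate; the route is written for the cinchonidinium salt, and the cinchoninium analogue is used if a test run shows the opposite sense.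

**Route**

Step 1
Reactants: 1 kaempferol
Product: 2 3,5,7,4'-tetra-O-acetylkaempferol
Conditions: Ac2O, pyridine, cat. DMAP, rt
Reagents that add atoms: acetic anhydride CC(=O)OC(C)=O
Why: Exhaustive O-acylation of phenols under nucleophilic catalysis, which also esterifies the hydrogen-bonded 5-OH.

Step 2
Reactants: 2 3,5,7,4'-tetra-O-acetylkaempferol
Product: 3 3,5,4'-tri-O-acetylkaempferol (7-OH free)
Conditions: PhSH, cat. imidazole, NMP, 0 °C
Reagents that add atoms: none
Why: Regioselective thiolysis of an aryl acetate, the 7-O-acetate being the ester of the most acidic flavonoid phenol and hence the best acyl donor, a selectivity established for peracetylated flavonols.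

Step 3
Reactants: 3 3,5,4'-tri-O-acetylkaempferol
Product: 4 3,5,4'-tri-O-acetyl-7-O-(methoxymethyl)kaempferol
Conditions: MOMCl, iPr2NEt, CH2Cl2, 0 °C to rt
Reagents that add atoms: chloromethyl methyl ether COCCl
Why: MOM ether formation by O-alkylation of the phenol with an α-chloro ether under amine base, conditions that leave aryl acetates in place.

Step 4
Reactants: 4 3,5,4'-tri-O-acetyl-7-O-(methoxymethyl)kaempferol
Product: 6 3,5,4'-tri-O-benzyl-7-O-(methoxymethyl)kaempferol, via 7-O-(methoxymethyl)kaempferol 5 (not isolated)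
Conditions: K2CO3, MeOH, rt, Ar; evaporate; then BnBr, K2CO3, DMF, 60 °C
Reagents that add atoms: benzyl bromide BrCc1ccccc1
Why: Base methanolysis of the three aryl acetates followed by Williamson benzylation in the same flask, where carbonate in warm DMF also alkylates the chelated 5-OH and the MOM acetal is inert to base.

Step 5
Reactants: 6 3,5,4'-tri-O-benzyl-7-O-(methoxymethyl)kaempferol
Product: 7 8-bromo-3,5,4'-tri-O-benzyl-7-O-(methoxymethyl)kaempferol
Conditions: NBS (1.0 equiv), DMF, 0 °C to rt, dark
Reagents that add atoms: N-bromosuccinimide O=C1CCC(=O)N1Br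
Why: Electrophilic aromatic bromination of the phloroglucinol-type A ring, which in 5,7-dialkoxyflavones occurs at C8 in preference to C6, under neutral conditions that spare the acetal.

Step 6
Reactants: 8 4,6-dihydroxybenzofuran-3(2H)-one
Product: 9 4,6-bis(benzyloxy)benzofuran-3(2H)-one
Conditions: BnBr (2.1 equiv), K2CO3, DMF, 60 °C
Reagents that add atoms: benzyl bromide BrCc1ccccc1
Why: Williamson ether synthesis on both phenols, with only a slight excess of benzyl bromide so that alkylation of the acidic C2 methylene stays minor.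

Step 7
Reactants: 10 4-hydroxybenzyl alcohol
Product: 11 4-(methoxymethoxy)benzyl alcohol
Conditions: MOMCl (1.0 equiv), K2CO3, acetone, 0 °C to rt
Reagents that add atoms: chloromethyl methyl ether COCCl
Why: Chemoselective O-alkylation, since carbonate deprotonates only the phenol and the phenoxide outcompetes the neutral benzylic alcohol for the chloro ether.

Step 8
Reactants: 11 4-(methoxymethoxy)benzyl alcohol
Product: 12 4-(methoxymethoxy)benzyl bromide
Conditions: CBr4, PPh3, CH2Cl2, 0 °C; used at once
Reagents that add atoms: carbon tetrabromide BrC(Br)(Br)Br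
Why: Appel bromination of a primary benzylic alcohol, free of strong acid so that the aryl MOM ether survives.

Step 9
Reactants: 9 4,6-bis(benzyloxy)benzofuran-3(2H)-one; 7 8-bromo-3,5,4'-tri-O-benzyl-7-O-(methoxymethyl)kaempferol
Product: 13 4,6-bis(benzyloxy)-2-[3,5,4'-tri-O-benzyl-7-O-(methoxymethyl)kaempferol-8-yl]benzofuran-3(2H)-one (racemic at the acidic C2–H)
Conditions: cat. Pd2(dba)3, cat. XPhos, K3PO4, degassed toluene, 90 °C, Ar
Reagents that add atoms: none
Why: Palladium-catalysed α-arylation of a ketone (Buchwald–Hartwig–Miura type) with a bulky biarylphosphine for the di-ortho-substituted bromide, the acidic benzofuranone (its enolate is an aromatic 3-oxidobenzofuran) needing only phosphate base, which leaves the chromone intact.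

Step 10
Reactants: 13 the 2-(kaempferol-8-yl)benzofuranone; 12 4-(methoxymethoxy)benzyl bromide
Product: 14 (S)-4,6-bis(benzyloxy)-2-[4-(methoxymethoxy)benzyl]-2-[3,5,4'-tri-O-benzyl-7-O-(methoxymethyl)kaempferol-8-yl]benzofuran-3(2H)-one
Conditions: cat. N-(9-anthracenylmethyl)-O-allylcinchonidinium bromide, Cs2CO3 (solid), toluene, −20 to 0 °C, Ar
Reagents that add atoms: none
Why: Asymmetric phase-transfer alkylation of an α-aryl cyclic ketone, in which the chiral ammonium cation pairs with the planar 3-oxidobenzofuran enolate and leaves one face of C2 open to the benzylic bromide, setting the quaternary (S) centre, while the soft benzylic electrophile favours carbon over oxygen.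

Step 11
Reactants: 14 the bis-MOM quaternary ketone
Product: 15 (S)-4,6-bis(benzyloxy)-2-(4-hydroxybenzyl)-2-(3,5,4'-tri-O-benzylkaempferol-8-yl)benzofuran-3(2H)-one (7-OH and side-chain 4-OH free)
Conditions: 2 M HCl, MeOH/THF, 45 °C
Reagents that add atoms: none
Why: Acid-catalysed transacetalisation of both aryl MOM ethers to methanol, under which benzyl ethers persist and the non-enolisable quaternary ketone cannot racemise.

Step 12
Reactants: 15 the 2-(4-hydroxybenzyl)-2-(7-hydroxyflavonol-8-yl)benzofuranone
Product: 19 (2S,2'R)-penta-O-benzyl spiro hemiketal, via first para-quinone methide 16 (not isolated), via C2'-H spiro-dihydrofuran 17 (not isolated), via alkoxy para-quinone methide 18 (not isolated)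
Conditions: DDQ (2.3 equiv), 1,4-dioxane/H2O 9:1, 0 °C to rt
Reagents that add atoms: water O
Why: DDQ removes hydride from C2' of the only phenol that has a para benzylic C–H (the phenol losing its proton) to give quinone methide 16, and O7–H adds to its exocyclic carbon in an oxa-1,6-addition, a 5-exo-trig closure of the dihydrofuran ring (O7, C7, C8, C2, C2') that restores the phenol in 17. The remaining C2'–H of 17 is still para-benzylic and now also α to oxygen, so a second equivalent of DDQ abstracts it and water adds to the resulting alkoxy quinone methide/oxocarbenium 18 to give the hemiketal. The closest known reactions are the DDQ oxidation of 4-alkylphenols in hydroxylic solvents, which runs through two quinone methide cycles at one benzylic carbon up to the carbonyl level, and DDQ-induced cyclisation of ortho-hydroxyaryl-substituted 4-hydroxybenzyl compounds to 2-aryl-dihydrobenzofurans and flavans. C2' is the only new stereocentre and is under thermodynamic control: the hemiketal opens reversibly to the 2-aroyl ketone and recloses, so the fixed C2 centre should select the epimer with OH cis to the C3 carbonyl (OH···O=C hydrogen bond) and the aryl group cis to the smaller O1. The step needs site selectivity among six benzylic CH2 groups and two free phenols, and this is secured because only the 4-hydroxybenzyl group combines a free phenol with a para C–H, while the 7-OH has none and the benzyl ether CH2 groups are not phenol-activated. The fully substituted C2 offers no β-hydrogen, which closes the exits to a styrene from 16 and to a benzofuran from 17, and capture of 16 by water instead of O7 would lead through the same ketone to the same hemiketal.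

Step 13
Reactants: 19 (2S,2'R)-penta-O-benzyl spiro hemiketal
Product: 20 CNP0283000.1, the (2S,2'R)-spiro hemiketal
Conditions: H2 (1 atm), 10% Pd/C, EtOAc/MeOH, rt
Reagents that add atoms: none
Why: Heterogeneous hydrogenolysis of aryl benzyl ethers at ambient pressure, under which the chromone double bond and the aryl ketones are not reduced, C2 is untouched and C2' stays at its equilibrium configuration.

**Compound list**

1 | kaempferol | O=c1c(O)c(-c2ccc(O)cc2)oc2cc(O)cc(O)c12 | starting material
2 | 3,5,7,4'-tetra-O-acetylkaempferol | O=c1c(OC(C)=O)c(-c2ccc(OC(C)=O)cc2)oc2cc(OC(C)=O)cc(OC(C)=O)c12 | intermediate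
3 | 3,5,4'-tri-O-acetylkaempferol (7-OH free) | O=c1c(OC(C)=O)c(-c2ccc(OC(C)=O)cc2)oc2cc(O)cc(OC(C)=O)c12 | intermediate
4 | 3,5,4'-tri-O-acetyl-7-O-(methoxymethyl)kaempferol | O=c1c(OC(C)=O)c(-c2ccc(OC(C)=O)cc2)oc2cc(OCOC)cc(OC(C)=O)c12 | intermediate
5 | 7-O-(methoxymethyl)kaempferol (not isolated) | O=c1c(O)c(-c2ccc(O)cc2)oc2cc(OCOC)cc(O)c12 | intermediate
6 | 3,5,4'-tri-O-benzyl-7-O-(methoxymethyl)kaempferol | O=c1c(OCc2ccccc2)c(-c2ccc(OCc3ccccc3)cc2)oc2cc(OCOC)cc(OCc3ccccc3)c12 | intermediate
7 | 8-bromo-3,5,4'-tri-O-benzyl-7-O-(methoxymethyl)kaempferol | O=c1c(OCc2ccccc2)c(-c2ccc(OCc3ccccc3)cc2)oc2c(Br)c(OCOC)cc(OCc3ccccc3)c12 | intermediate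
8 | 4,6-dihydroxybenzofuran-3(2H)-one | O=C1COc2cc(O)cc(O)c12 | starting material
9 | 4,6-bis(benzyloxy)benzofuran-3(2H)-one | O=C1COc2cc(OCc3ccccc3)cc(OCc3ccccc3)c12 | intermediate
10 | 4-hydroxybenzyl alcohol | OCc1ccc(O)cc1 | starting material
11 | 4-(methoxymethoxy)benzyl alcohol | OCc1ccc(OCOC)cc1 | intermediate
12 | 4-(methoxymethoxy)benzyl bromide | BrCc1ccc(OCOC)cc1 | intermediate
13 | 4,6-bis(benzyloxy)-2-[3,5,4'-tri-O-benzyl-7-O-(methoxymethyl)kaempferol-8-yl]benzofuran-3(2H)-one, racemic | O=C1c2c(OCc3ccccc3)cc(OCc3ccccc3)cc2OC1c1c(OCOC)cc(OCc2ccccc2)c2c(=O)c(OCc3ccccc3)c(-c3ccc(OCc4ccccc4)cc3)oc12 | intermediate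
14 | (S)-4,6-bis(benzyloxy)-2-[4-(methoxymethoxy)benzyl]-2-[3,5,4'-tri-O-benzyl-7-O-(methoxymethyl)kaempferol-8-yl]benzofuran-3(2H)-one | O=C1c2c(OCc3ccccc3)cc(OCc3ccccc3)cc2O[C@@]1(Cc1ccc(OCOC)cc1)c1c(OCOC)cc(OCc2ccccc2)c2c(=O)c(OCc3ccccc3)c(-c3ccc(OCc4ccccc4)cc3)oc12 | intermediate
15 | (S)-4,6-bis(benzyloxy)-2-(4-hydroxybenzyl)-2-(3,5,4'-tri-O-benzylkaempferol-8-yl)benzofuran-3(2H)-one | O=C1c2c(OCc3ccccc3)cc(OCc3ccccc3)cc2O[C@@]1(Cc1ccc(O)cc1)c1c(O)cc(OCc2ccccc2)c2c(=O)c(OCc3ccccc3)c(-c3ccc(OCc4ccccc4)cc3)oc12 | intermediate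
16 | first para-quinone methide: C2 bears a CH= group that is the exocyclic carbon of a cyclohexa-2,5-dien-4-one (C2 arrangement as in 15; not isolated) | O=C1c2c(OCc3ccccc3)cc(OCc3ccccc3)cc2O[C@@]1(C=C1C=CC(=O)C=C1)c1c(O)cc(OCc2ccccc2)c2c(=O)c(OCc3ccccc3)c(-c3ccc(OCc4ccccc4)cc3)oc12 | intermediate
17 | penta-O-benzyl spiro-dihydrofuran with C2'–H and 4-hydroxyphenyl on C2', C2' epimers (C2 arrangement unchanged, formally R by CIP; not isolated) | O=C1c2c(OCc3ccccc3)cc(OCc3ccccc3)cc2O[C@@]12c1c(cc(OCc3ccccc3)c3c(=O)c(OCc4ccccc4)c(-c4ccc(OCc5ccccc5)cc4)oc13)OC2c1ccc(O)cc1 | intermediate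
18 | alkoxy para-quinone methide: C2' double-bonded to the cyclohexa-2,5-dien-4-one ring (C2 arrangement unchanged; not isolated) | O=C1c2c(OCc3ccccc3)cc(OCc3ccccc3)cc2O[C@@]12c1c(cc(OCc3ccccc3)c3c(=O)c(OCc4ccccc4)c(-c4ccc(OCc5ccccc5)cc4)oc13)OC2=C1C=CC(=O)C=C1 | intermediate
19 | (2S,2'R)-penta-O-benzyl spiro hemiketal (benzyl on benzofuranone O4 and O6 and on flavonol O3, O5, O4'; hemiketal OH and 4-hydroxyphenyl OH free) | O=C1c2c(OCc3ccccc3)cc(OCc3ccccc3)cc2O[C@@]12c1c(cc(OCc3ccccc3)c3c(=O)c(OCc4ccccc4)c(-c4ccc(OCc5ccccc5)cc4)oc13)O[C@]2(O)c1ccc(O)cc1 | intermediate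
20 | CNP0283000.1: 4,6-dihydroxybenzofuran-3(2H)-one spiro-fused at C2 (S) to a 2-hydroxy-2-(4-hydroxyphenyl)-2,3-dihydrofuran (hemiketal carbon R) annulated to kaempferol through O7–C7–C8 | O=C1c2c(O)cc(O)cc2O[C@@]12c1c(cc(O)c3c(=O)c(O)c(-c4ccc(O)cc4)oc13)O[C@]2(O)c1ccc(O)cc1 | target

**Step count and risks**

Total: 13 steps. Longest linear sequence: 10 steps (steps 1–5 and 9–13).

Step 12 (key step). The quinone methide may be diverted: an acyl or aryl group can shift from the neighbouring quaternary carbon, O7 can attack the ring carbon para to oxygen instead of C2', or the sequence can stall after the first oxidation. The fallback builds the carbonyl oxidation level at C2' without oxidising a phenol. It sets out from 13: the lithium enolate (LiHMDS, THF, −78 °C) adds to 4-(methoxymethoxy)benzaldehyde to give the racemic aldol adduct 4,6-bis(benzyloxy)-2-{hydroxy[4-(methoxymethoxy)phenyl]methyl}-2-(protected kaempferol-8-yl)benzofuranone F1. Dess–Martin oxidation should give the 2-aroyl ketone F2. HCl in MeOH/THF removes both MOM groups, and the freed 7-OH closes onto the aroyl carbonyl to give the racemic penta-O-benzyl hemiketal F3. Preparative HPLC on a chiral stationary phase delivers 19, where the fallback rejoins the route.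

Step 10. The bulky di-ortho-substituted aryl group next to the reacting carbon may loosen the ion pair and give poor facial selectivity, or alkylation may go to the enolate oxygen. The fallback replaces catalytic induction by resolution. It sets out from 13: the lithium enolate (LiHMDS, THF, −78 to 0 °C), which favours C-alkylation, is benzylated with 12 to give the racemic quaternary ketone F4. Its enantiomers are separated by preparative chromatography on a polysaccharide chiral phase, and the (S)-enantiomer is 14, where the route resumes.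

Step 9. Oxidative addition and reductive elimination at the hindered, electron-rich bromide may be slow, so that hydrodebromination of 7 or oxidative degradation of the product enolate takes over. The fallback turns the enolate coupling into a biaryl-type cross-coupling. It sets out from 9: TBSOTf/Et3N gives the enol silyl ether 4,6-bis(benzyloxy)-3-(tert-butyldimethylsilyloxy)benzofuran F5. Lithiation at C2 (n-BuLi, THF, −78 °C) and transmetalation with ZnCl2 give the benzofuran-2-ylzinc chloride F6. Negishi coupling with 7 (Pd2(dba)3, SPhos, THF, 60 °C) should give the 2-(kaempferol-8-yl)-3-silyloxybenzofuran F7. TBAF buffered with AcOH releases the ketone 13, where the route resumes.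

**Further compounds**

F1 | step 12 | 4,6-bis(benzyloxy)-2-{hydroxy[4-(methoxymethoxy)phenyl]methyl}-2-[3,5,4'-tri-O-benzyl-7-O-(methoxymethyl)kaempferol-8-yl]benzofuran-3(2H)-one, racemic diastereomer mixture | O=C1c2c(OCc3ccccc3)cc(OCc3ccccc3)cc2OC1(C(O)c1ccc(OCOC)cc1)c1c(OCOC)cc(OCc2ccccc2)c2c(=O)c(OCc3ccccc3)c(-c3ccc(OCc4ccccc4)cc3)oc12
F2 | step 12 | 4,6-bis(benzyloxy)-2-[4-(methoxymethoxy)benzoyl]-2-[3,5,4'-tri-O-benzyl-7-O-(methoxymethyl)kaempferol-8-yl]benzofuran-3(2H)-one, racemic | O=C1c2c(OCc3ccccc3)cc(OCc3ccccc3)cc2OC1(C(=O)c1ccc(OCOC)cc1)c1c(OCOC)cc(OCc2ccccc2)c2c(=O)c(OCc3ccccc3)c(-c3ccc(OCc4ccccc4)cc3)oc12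
F3 | step 12 | racemic penta-O-benzyl spiro hemiketal (racemate of 19) | O=C1c2c(OCc3ccccc3)cc(OCc3ccccc3)cc2OC12c1c(cc(OCc3ccccc3)c3c(=O)c(OCc4ccccc4)c(-c4ccc(OCc5ccccc5)cc4)oc13)OC2(O)c1ccc(O)cc1
F4 | step 10 | racemic 4,6-bis(benzyloxy)-2-[4-(methoxymethoxy)benzyl]-2-[3,5,4'-tri-O-benzyl-7-O-(methoxymethyl)kaempferol-8-yl]benzofuran-3(2H)-one (racemate of 14) | O=C1c2c(OCc3ccccc3)cc(OCc3ccccc3)cc2OC1(Cc1ccc(OCOC)cc1)c1c(OCOC)cc(OCc2ccccc2)c2c(=O)c(OCc3ccccc3)c(-c3ccc(OCc4ccccc4)cc3)oc12
F5 | step 9 | 4,6-bis(benzyloxy)-3-(tert-butyldimethylsilyloxy)benzofuran | CC(C)(C)[Si](C)(C)Oc1coc2cc(OCc3ccccc3)cc(OCc3ccccc3)c12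
F6 | step 9 | [4,6-bis(benzyloxy)-3-(tert-butyldimethylsilyloxy)benzofuran-2-yl]zinc chloride | CC(C)(C)[Si](C)(C)Oc1c([Zn]Cl)oc2cc(OCc3ccccc3)cc(OCc3ccccc3)c12
F7 | step 9 | 4,6-bis(benzyloxy)-3-(tert-butyldimethylsilyloxy)-2-[3,5,4'-tri-O-benzyl-7-O-(methoxymethyl)kaempferol-8-yl]benzofuran | CC(C)(C)[Si](C)(C)Oc1c(oc2cc(OCc3ccccc3)cc(OCc3ccccc3)c12)-c1c(OCOC)cc(OCc2ccccc2)c2c(=O)c(OCc3ccccc3)c(-c3ccc(OCc4ccccc4)cc3)oc12
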